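**Plan**

1. The target is the (1R,5S,6S)-7-oxabicyclo[4.1.0]hept-3-en-2-one in which the tertiary OH is anti to the oxirane oxygen. The retrosynthesis cuts C4'–C5' of the lower trienamide (back to a terminal enyne on C5 and the (E)-3-iodoacrylamide of the cyclopentenone ring), then the upper amide N–C(O) bond (nitrogen traced back to an azide), then the carbinol–alkenyl bond C5–C1', then the oxirane.
2. Forward: quinone monoketal 1 (the six-membered ring is bought) gets a relay oxirane on one enone (step 1), and the alkenyllithium adds anti to it (step 3). That oxirane is then spent: azide opening and elimination turn it into the enamide C=C–N (steps 6, 11). The real oxirane is made last, on the other enone (step 12).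
3. Stereochemistry: C5 comes from addition anti to the relay oxirane; C1 and C6 from peroxide attack anti to the C5–OSiEt3 bond. The E alkenes come from the Wittig, Horner–Wadsworth–Emmons and Stille partners, from the E iodide 26 and, in the key step, from syn-hydrostannation.
4. Key event: a one-pot palladium-catalysed hydrostannation/Stille coupling that turns the terminal alkyne of 23 into a dienylmetal and joins it to iodoacrylamide 29. It is made possible by the single terminal C≡C–H (C3'≡C4') on the C5 side chain, which passes through the core chemistry as a latent dienyl nucleophile, and by the C5'–I bond β to the amide carbonyl C7' of the cyclopentenone-ring amide, the only carbon–halogen bond present.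
5. Three branches converge: the core (steps 1–6, 11–13), the trienoyl chloride (steps 7–10) and the iodoacrylamide of the cyclopentenone ring (steps 14–16).

Key step: step 17

Remark: the cinchonidinium catalyst is assumed to give the (1S,6R) epoxide 2 from the unsubstituted monoketal; if the sense is opposite, the pseudo-enantiomeric cinchoninium salt is used with no other change.

Remark: (2E)-3-iodoprop-2-enoic acid 26 is taken to be a commercial compound.

Side-chain carbons are numbered C1' (on the carbinol) to C7' (amide carbonyl).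

**Route**

Step 1
Reactants: 1 4,4-dimethoxycyclohexa-2,5-dien-1-one
Product: 2 (1S,6R)-5,5-dimethoxy-7-oxabicyclo[4.1.0]hept-3-en-2-one
Conditions: t-BuOOH (70 % aq., 1.1 equiv), N-benzylcinchonidinium chloride (10 mol %), NaOH (aq.), toluene, 0 °C
Reagents that add atoms: tert-butyl hydroperoxide, CC(C)(C)OO
Why: Weitz–Scheffer epoxidation under chiral phase-transfer catalysis: the two enone C=C bonds of 1 are homotopic, so mono-epoxidation desymmetrises the ring, with the peroxide anion ion-paired to the chiral ammonium cation choosing the enone face; the (1S,6R) oxirane is only a relay and is consumed in step 6.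

Step 2
Reactants: 3 (E)-1,2-bis(tributylstannyl)ethene; 4 (bromoethynyl)trimethylsilane
Product: 5 tributyl[(E)-4-(trimethylsilyl)but-1-en-3-yn-1-yl]stannane
Conditions: PdCl2(MeCN)2 (3 mol %), DMF, rt, dark, 3 in twofold excess
Reagents that add atoms: none
Why: Stille coupling of an alkenylstannane with a 1-bromoalkyne; the excess of 3 should hold the coupling to one tin terminus, and the E geometry is retained.

Step 3
Reactants: 5 tributyl[(E)-4-(trimethylsilyl)but-1-en-3-yn-1-yl]stannane; 2 (1S,6R)-5,5-dimethoxy-7-oxabicyclo[4.1.0]hept-3-en-2-one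
Product: 7 (1S,2R,6R)-5,5-dimethoxy-2-[(E)-4-(trimethylsilyl)but-1-en-3-yn-1-yl]-7-oxabicyclo[4.1.0]hept-3-en-2-ol, via alkenyllithium 6 (not isolated)
Conditions: n-BuLi (1.0 equiv to 5), THF, −78 °C; then 2, −78 °C; then H2O
Reagents that add atoms: none
Why: Tin–lithium exchange, then 1,2-addition of the alkenyllithium to the enone carbonyl from the face anti to the adjacent oxirane oxygen (the usual course for epoxyquinone monoketals); this fixes the tertiary carbinol, the future C5 of the target, with OH cis to the relay oxirane.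

Step 4
Reactants: 7 (1S,2R,6R)-5,5-dimethoxy-2-[(E)-4-(trimethylsilyl)but-1-en-3-yn-1-yl]-7-oxabicyclo[4.1.0]hept-3-en-2-ol
Product: 8 (1R,5R,6S)-5-hydroxy-5-[(E)-4-(trimethylsilyl)but-1-en-3-yn-1-yl]-7-oxabicyclo[4.1.0]hept-3-en-2-one
Conditions: Montmorillonite K10, wet CH2Cl2, rt
Reagents that add atoms: water, O
Why: Mild acid-clay hydrolysis of the dimethyl ketal, which the tertiary allylic alcohol and the oxirane should tolerate, unmasks the ketone so that the relay oxirane becomes an α,β-epoxy ketone.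

Step 5
Reactants: 8 (1R,5R,6S)-5-hydroxy-5-[(E)-4-(trimethylsilyl)but-1-en-3-yn-1-yl]-7-oxabicyclo[4.1.0]hept-3-en-2-one
Product: 9 (1R,5R,6S)-5-[(triethylsilyl)oxy]-5-[(E)-4-(trimethylsilyl)but-1-en-3-yn-1-yl]-7-oxabicyclo[4.1.0]hept-3-en-2-one
Conditions: Et3SiOTf, 2,6-lutidine, CH2Cl2, −78 °C
Reagents that add atoms: triethylsilyl trifluoromethanesulfonate, CC[Si](CC)(CC)OS(=O)(=O)C(F)(F)F
Why: Silylation of the hindered tertiary alcohol with a silyl triflate removes the hydrogen-bond donor and installs the group that shields this face in step 12.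

Step 6
Reactants: 9 (1R,5R,6S)-5-[(triethylsilyl)oxy]-5-[(E)-4-(trimethylsilyl)but-1-en-3-yn-1-yl]-7-oxabicyclo[4.1.0]hept-3-en-2-one
Product: 12 (4R)-2-azido-4-[(triethylsilyl)oxy]-4-[(E)-4-(trimethylsilyl)but-1-en-3-yn-1-yl]cyclohexa-2,5-dien-1-one, via azido alcohol 10 (not isolated), via azido mesylate 11 (not isolated)
Conditions: NaN3, AcOH, DMF, 0 °C to rt; then MsCl, Et3N, CH2Cl2, 0 °C
Reagents that add atoms: sodium azide, [Na+].[N-]=[N+]=[N-]
Why: SN2 opening of the α,β-epoxy ketone by azide at the carbonyl-activated α-carbon (the β-carbon is neopentylic), then mesylation of the secondary β-hydroxyl and E1cB loss of mesylate should give the 2-azidoenone; both relay stereocentres are erased and the carbinol carbon remains the only stereocentre.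

Step 7
Reactants: 13 4-methylpentanal; 14 (triphenyl-λ5-phosphanylidene)acetaldehyde
Product: 15 (E)-6-methylhept-2-enal
Conditions: toluene, 80 °C, 13 in slight excess (1.2 equiv)
Reagents that add atoms: none
Why: Wittig reaction of a stabilised formyl ylide, E-selective; the deficit of ylide limits a second homologation.

Step 8
Reactants: 15 (E)-6-methylhept-2-enal; 16 ethyl (E)-4-(diethoxyphosphoryl)but-2-enoate
Product: 17 ethyl (2E,4E,6E)-10-methylundeca-2,4,6-trienoate
Conditions: LiN(SiMe3)2, THF, −78 to 0 °C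
Reagents that add atoms: none
Why: Vinylogous Horner–Wadsworth–Emmons olefination; the stabilised phosphonate anion should form the new C4=C5 bond E while the crotonate double bond stays E.

Step 9
Reactants: 17 ethyl (2E,4E,6E)-10-methylundeca-2,4,6-trienoate
Product: 18 (2E,4E,6E)-10-methylundeca-2,4,6-trienoic acid
Conditions: LiOH, THF/MeOH/H2O, rt; then 1 M HCl
Reagents that add atoms: lithium hydroxide, [Li+].[OH-]
Why: Ester saponification under conditions mild enough not to isomerise the triene.

Step 10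
Reactants: 18 (2E,4E,6E)-10-methylundeca-2,4,6-trienoic acid
Product: 19 (2E,4E,6E)-10-methylundeca-2,4,6-trienoyl chloride
Conditions: (COCl)2, DMF (cat.), CH2Cl2, 0 °C to rt; used crude
Reagents that add atoms: oxalyl chloride, O=C(Cl)C(=O)Cl
Why: Acid chloride formation through the chloroiminium (Vilsmeier-type) activation, which leaves the triene untouched.

Step 11
Reactants: 12 (4R)-2-azido-4-[(triethylsilyl)oxy]-4-[(E)-4-(trimethylsilyl)but-1-en-3-yn-1-yl]cyclohexa-2,5-dien-1-one; 19 (2E,4E,6E)-10-methylundeca-2,4,6-trienoyl chloride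
Product: 21 (2E,4E,6E)-10-methyl-N-[(3R)-6-oxo-3-[(triethylsilyl)oxy]-3-[(E)-4-(trimethylsilyl)but-1-en-3-yn-1-yl]cyclohexa-1,4-dien-1-yl]undeca-2,4,6-trienamide, via iminophosphorane 20 (not isolated)
Conditions: PPh3, THF, 0 °C to rt; then 19, 0 °C; then aq. NaHCO3
Reagents that add atoms: none
Why: Staudinger reaction to the N-vinyl iminophosphorane, which should be acylated at nitrogen by 19 and hydrolysed to the secondary enamide without freeing the labile 2-aminodienone.

Step 12
Reactants: 21 (2E,4E,6E)-10-methyl-N-[(3R)-6-oxo-3-[(triethylsilyl)oxy]-3-[(E)-4-(trimethylsilyl)but-1-en-3-yn-1-yl]cyclohexa-1,4-dien-1-yl]undeca-2,4,6-trienamide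
Product: 22 (2E,4E,6E)-10-methyl-N-[(1R,5S,6S)-2-oxo-5-[(triethylsilyl)oxy]-5-[(E)-4-(trimethylsilyl)but-1-en-3-yn-1-yl]-7-oxabicyclo[4.1.0]hept-3-en-3-yl]undeca-2,4,6-trienamide
Conditions: t-BuOOH (in decane), DBU, THF, 0 °C
Reagents that add atoms: tert-butyl hydroperoxide, CC(C)(C)OO
Why: Weitz–Scheffer epoxidation: the peroxide anion should add only to the unsubstituted enone (the amido-substituted enone is deactivated as its amidate) and, in the Felkin–Anh sense known for 4-silyloxy enones, anti to the C–O bond and away from the Et3SiO group that can no longer donate a hydrogen bond, so the oxirane forms on the face of the enynyl group and sets C1 (R) and C6 (S) relative to C5.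

Step 13
Reactants: 22 (2E,4E,6E)-10-methyl-N-[(1R,5S,6S)-2-oxo-5-[(triethylsilyl)oxy]-5-[(E)-4-(trimethylsilyl)but-1-en-3-yn-1-yl]-7-oxabicyclo[4.1.0]hept-3-en-3-yl]undeca-2,4,6-trienamide
Product: 23 (2E,4E,6E)-N-[(1R,5S,6S)-5-[(E)-but-1-en-3-yn-1-yl]-5-hydroxy-2-oxo-7-oxabicyclo[4.1.0]hept-3-en-3-yl]-10-methylundeca-2,4,6-trienamide
Conditions: Bu4NF (3 equiv), AcOH (3.5 equiv), THF, 0 °C to rt
Reagents that add atoms: none
Why: Fluoride cleaves the alkynyl C–Si and the tertiary O–Si bonds; the acetic acid buffer keeps the liberated tertiary alcohol protonated and so should prevent a Payne rearrangement onto the anti oxirane.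

Step 14
Reactants: 24 cyclopentane-1,3-dione
Product: 25 2-diazocyclopentane-1,3-dione
Conditions: 4-acetamidobenzenesulfonyl azide, Et3N, MeCN, 0 °C to rt
Reagents that add atoms: 4-acetamidobenzenesulfonyl azide, CC(=O)Nc1ccc(cc1)S(=O)(=O)N=[N+]=[N-]
Why: Regitz diazo transfer to the acidic C2–H of the 1,3-dione.

Step 15
Reactants: 26 (2E)-3-iodoprop-2-enoic acid
Product: 28 (2E)-3-iodoprop-2-enamide, via acid chloride 27 (not isolated)
Conditions: (COCl)2, DMF (cat.), CH2Cl2, 0 °C to rt, evaporate; then NH3 (0.5 M in 1,4-dioxane, 2.2 equiv), THF, −78 °C, dark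
Reagents that add atoms: ammonia, N
Why: Acid chloride formation followed by aminolysis; at −78 °C acyl substitution should be far faster than addition–elimination of ammonia at the β-iodo carbon, and the E geometry of the iodoalkene is kept.

Step 16
Reactants: 25 2-diazocyclopentane-1,3-dione; 28 (2E)-3-iodoprop-2-enamide
Product: 29 (2E)-N-(2-hydroxy-5-oxocyclopent-1-en-1-yl)-3-iodoprop-2-enamide
Conditions: Rh2(OAc)4 (1 mol %), ClCH2CH2Cl, 70 °C, dark
Reagents that add atoms: none
Why: Rhodium-carbenoid N–H insertion into the primary amide (the electrophilic carbenoid should not cyclopropanate the electron-poor iodoalkene, and any ylide formed at iodine should revert), and the product tautomerises to the enol form that is the aminocyclopentenone unit of the target.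

Step 17
Reactants: 23 (2E,4E,6E)-N-[(1R,5S,6S)-5-[(E)-but-1-en-3-yn-1-yl]-5-hydroxy-2-oxo-7-oxabicyclo[4.1.0]hept-3-en-3-yl]-10-methylundeca-2,4,6-trienamide; 29 (2E)-N-(2-hydroxy-5-oxocyclopent-1-en-1-yl)-3-iodoprop-2-enamide
Product: 31 (2E,4E,6E)-N-[(1R,5S,6S)-5-hydroxy-5-[(1E,3E,5E)-7-[(2-hydroxy-5-oxocyclopent-1-en-1-yl)amino]-7-oxohepta-1,3,5-trien-1-yl]-2-oxo-7-oxabicyclo[4.1.0]hept-3-en-3-yl]-10-methylundeca-2,4,6-trienamide, via dienylstannane 30 (not isolated)
Conditions: Bu3SnH (1.1 equiv, slow addition), Pd2(dba)3 (2.5 mol %), Cy3P·HBF4 (10 mol %), i-Pr2NEt (20 mol %), THF, 0 °C; then 29 (1.2 equiv), CuI (10 mol %), DMF, rt, dark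
Reagents that add atoms: none
Why: Zerovalent palladium inserts into the Sn–H bond and delivers H and SnBu3 syn across the only C≡C, with tin at the unhindered terminal carbon C4' and hydrogen at C3', so the latent alkyne becomes the (1E,3E)-dienylstannane 30; once the tin hydride is consumed, the same catalyst undergoes oxidative addition to the C–I bond of 29, tin-to-palladium transmetalation (assisted by CuI) and reductive elimination, which forms the C4'–C5' bond with retention at both alkenes. The closest known reaction type is the one-pot palladium-catalysed hydrostannation/Stille coupling of terminal alkynes with alkenyl halides, and the Stille half is a reaction type known to tolerate free hydroxyl groups, epoxides and enones. No ring is closed and no stereocentre is formed; the C3'=C4' geometry comes from the syn addition and the C5'=C6' geometry from the E iodide. The step needs chemoselectivity of the tin hydride for the alkyne over the enone, the epoxy ketone and the trienamide (alkyne hydrostannation is much faster under palladium catalysis, and slow addition keeps the hydride concentration low), regioselectivity for tin at C4' (terminal position, bulky Cy3P ligand) and the stated order of addition, so that no tin hydride is left to reduce the C–I bond. The medium is neutral and at or below room temperature, which the epoxy ketone, the free tertiary alcohol and the enol of 29 should tolerate.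

**Compound list**

1 | 4,4-dimethoxycyclohexa-2,5-dien-1-one | COC1(OC)C=CC(=O)C=C1 | starting material
2 | (1S,6R)-5,5-dimethoxy-7-oxabicyclo[4.1.0]hept-3-en-2-one | COC1(OC)C=CC(=O)[C@H]2O[C@@H]12 | intermediate
3 | (E)-1,2-bis(tributylstannyl)ethene | CCCC[Sn](CCCC)(CCCC)/C=C/[Sn](CCCC)(CCCC)CCCC | starting material
4 | (bromoethynyl)trimethylsilane | C[Si](C)(C)C#CBr | starting material
5 | tributyl[(E)-4-(trimethylsilyl)but-1-en-3-yn-1-yl]stannane | CCCC[Sn](CCCC)(CCCC)/C=C/C#C[Si](C)(C)C | intermediate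
6 | [(E)-4-(trimethylsilyl)but-1-en-3-yn-1-yl]lithium | [Li]/C=C/C#C[Si](C)(C)C | intermediate
7 | (1S,2R,6R)-5,5-dimethoxy-2-[(E)-4-(trimethylsilyl)but-1-en-3-yn-1-yl]-7-oxabicyclo[4.1.0]hept-3-en-2-ol | C[Si](C)(C)C#C/C=C/[C@@]1(O)C=CC(OC)(OC)[C@@H]2O[C@H]12 | intermediate
8 | (1R,5R,6S)-5-hydroxy-5-[(E)-4-(trimethylsilyl)but-1-en-3-yn-1-yl]-7-oxabicyclo[4.1.0]hept-3-en-2-one | C[Si](C)(C)C#C/C=C/[C@@]1(O)C=CC(=O)[C@@H]2O[C@H]12 | intermediate
9 | (1R,5R,6S)-5-[(triethylsilyl)oxy]-5-[(E)-4-(trimethylsilyl)but-1-en-3-yn-1-yl]-7-oxabicyclo[4.1.0]hept-3-en-2-one | C[Si](C)(C)C#C/C=C/[C@@]1(O[Si](CC)(CC)CC)C=CC(=O)[C@@H]2O[C@H]12 | intermediate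
10 | (4R,5S,6S)-6-azido-5-hydroxy-4-[(triethylsilyl)oxy]-4-[(E)-4-(trimethylsilyl)but-1-en-3-yn-1-yl]cyclohex-2-en-1-one | C[Si](C)(C)C#C/C=C/[C@@]1(O[Si](CC)(CC)CC)C=CC(=O)[C@@H](N=[N+]=[N-])[C@@H]1O | intermediate
11 | (4R,5S,6S)-6-azido-5-(methanesulfonyloxy)-4-[(triethylsilyl)oxy]-4-[(E)-4-(trimethylsilyl)but-1-en-3-yn-1-yl]cyclohex-2-en-1-one | C[Si](C)(C)C#C/C=C/[C@@]1(O[Si](CC)(CC)CC)C=CC(=O)[C@@H](N=[N+]=[N-])[C@@H]1OS(C)(=O)=O | intermediate
12 | (4R)-2-azido-4-[(triethylsilyl)oxy]-4-[(E)-4-(trimethylsilyl)but-1-en-3-yn-1-yl]cyclohexa-2,5-dien-1-one | C[Si](C)(C)C#C/C=C/[C@@]1(O[Si](CC)(CC)CC)C=CC(=O)C(N=[N+]=[N-])=C1 | intermediate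
13 | 4-methylpentanal | CC(C)CCC=O | starting material
14 | (triphenyl-λ5-phosphanylidene)acetaldehyde | O=CC=P(c1ccccc1)(c1ccccc1)c1ccccc1 | starting material
15 | (E)-6-methylhept-2-enal | CC(C)CC/C=C/C=O | intermediate
16 | ethyl (E)-4-(diethoxyphosphoryl)but-2-enoate | CCOC(=O)/C=C/CP(=O)(OCC)OCC | starting material
17 | ethyl (2E,4E,6E)-10-methylundeca-2,4,6-trienoate | CC(C)CC/C=C/C=C/C=C/C(=O)OCC | intermediate
18 | (2E,4E,6E)-10-methylundeca-2,4,6-trienoic acid | CC(C)CC/C=C/C=C/C=C/C(=O)O | intermediate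
19 | (2E,4E,6E)-10-methylundeca-2,4,6-trienoyl chloride | CC(C)CC/C=C/C=C/C=C/C(=O)Cl | intermediate
20 | (4R)-4-[(triethylsilyl)oxy]-4-[(E)-4-(trimethylsilyl)but-1-en-3-yn-1-yl]-2-[(triphenyl-λ5-phosphanylidene)amino]cyclohexa-2,5-dien-1-one | C[Si](C)(C)C#C/C=C/[C@@]1(O[Si](CC)(CC)CC)C=CC(=O)C(N=P(c2ccccc2)(c2ccccc2)c2ccccc2)=C1 | intermediate
21 | (2E,4E,6E)-10-methyl-N-[(3R)-6-oxo-3-[(triethylsilyl)oxy]-3-[(E)-4-(trimethylsilyl)but-1-en-3-yn-1-yl]cyclohexa-1,4-dien-1-yl]undeca-2,4,6-trienamide | CC(C)CC/C=C/C=C/C=C/C(=O)NC1=C[C@@](O[Si](CC)(CC)CC)(/C=C/C#C[Si](C)(C)C)C=CC1=O | intermediate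
22 | (2E,4E,6E)-10-methyl-N-[(1R,5S,6S)-2-oxo-5-[(triethylsilyl)oxy]-5-[(E)-4-(trimethylsilyl)but-1-en-3-yn-1-yl]-7-oxabicyclo[4.1.0]hept-3-en-3-yl]undeca-2,4,6-trienamide | CC(C)CC/C=C/C=C/C=C/C(=O)NC1=C[C@@](O[Si](CC)(CC)CC)(/C=C/C#C[Si](C)(C)C)[C@H]2O[C@H]2C1=O | intermediate
23 | (2E,4E,6E)-N-[(1R,5S,6S)-5-[(E)-but-1-en-3-yn-1-yl]-5-hydroxy-2-oxo-7-oxabicyclo[4.1.0]hept-3-en-3-yl]-10-methylundeca-2,4,6-trienamide | CC(C)CC/C=C/C=C/C=C/C(=O)NC1=C[C@@](O)(/C=C/C#C)[C@H]2O[C@H]2C1=O | intermediate
24 | cyclopentane-1,3-dione | O=C1CCC(=O)C1 | starting material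
25 | 2-diazocyclopentane-1,3-dione | [N-]=[N+]=C1C(=O)CCC1=O | intermediate
26 | (2E)-3-iodoprop-2-enoic acid | OC(=O)/C=C/I | starting material
27 | (2E)-3-iodoprop-2-enoyl chloride | ClC(=O)/C=C/I | intermediate
28 | (2E)-3-iodoprop-2-enamide | NC(=O)/C=C/I | intermediate
29 | (2E)-N-(2-hydroxy-5-oxocyclopent-1-en-1-yl)-3-iodoprop-2-enamide | I/C=C/C(=O)NC1=C(O)CCC1=O | intermediate
30 | (2E,4E,6E)-N-[(1R,5S,6S)-5-hydroxy-2-oxo-5-[(1E,3E)-4-(tributylstannyl)buta-1,3-dien-1-yl]-7-oxabicyclo[4.1.0]hept-3-en-3-yl]-10-methylundeca-2,4,6-trienamide | CC(C)CC/C=C/C=C/C=C/C(=O)NC1=C[C@@](O)(/C=C/C=C/[Sn](CCCC)(CCCC)CCCC)[C@H]2O[C@H]2C1=O | intermediate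
31 | (2E,4E,6E)-N-[(1R,5S,6S)-5-hydroxy-5-[(1E,3E,5E)-7-[(2-hydroxy-5-oxocyclopent-1-en-1-yl)amino]-7-oxohepta-1,3,5-trien-1-yl]-2-oxo-7-oxabicyclo[4.1.0]hept-3-en-3-yl]-10-methylundeca-2,4,6-trienamide | CC(C)CC/C=C/C=C/C=C/C(=O)NC1=C[C@@](O)(/C=C/C=C/C=C/C(=O)NC2=C(O)CCC2=O)[C@H]2O[C@H]2C1=O | target

**Summary**

Total step count: 17. Longest linear sequence: 9 steps (steps 1, 3, 4, 5, 6, 11, 12, 13, 17).

Steps most likely to fail:

1) Step 17. The tin hydride may add with the reverse regiochemistry (tin at C3'), it may reduce the ring enone in competition with the alkyne, or the dienylstannane may be protodestannylated by the acidic enol of 29 before it transmetalates. The fallback changes the metalloid and the hydrometalation mechanism and sets out from 23: platinum-catalysed hydrosilylation (HSi(OEt)3, Pt2[(CH2=CHSiMe2)2O]3, t-Bu3P, THF, rt) is terminal- and syn-selective and uses no reagent able to reduce an enone, and should give the (1E,3E)-dienyl(triethoxy)silane F1. A fluoride-promoted Hiyama coupling of F1 with 29 (Bu4NF·3H2O, Pd2(dba)3, THF, rt) comes back to the route at 31.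

2) Step 1. The ion-paired peroxide may discriminate poorly between the enone faces of a monoketal that has no anchoring substituent, so that material of low enantiomeric purity is carried forward. The fallback replaces catalyst control by an auxiliary and sets out from 1: acid-catalysed transketalisation with (1R,2R)-1,2-diphenylethane-1,2-diol gives the C2-symmetric spiroketal F2. Its Weitz–Scheffer epoxidation (t-BuOOH, DBU) gives diastereomers instead of enantiomers, so the epoxide F3 can be taken to a single stereoisomer by crystallisation whatever the level of induction. Addition of 6 as in step 3 gives the adduct F4, and aqueous acid hydrolysis of the ketal comes back to the route at 8.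

3) Step 11. The N-vinyl iminophosphorane may be acylated at carbon, or be hydrolysed to the labile 2-aminodienone before it is acylated. The fallback avoids any reduced nitrogen species and sets out from 19: NaSH (THF/H2O, 0 °C, then dilute acid) gives the thioacid F5, which should couple directly with the electron-poor azide 12 (2,6-lutidine, MeCN, rt) with loss of dinitrogen and sulfur, coming back to the route at 21.

**Further compounds**

F1 | step 17 | (2E,4E,6E)-N-[(1R,5S,6S)-5-hydroxy-2-oxo-5-[(1E,3E)-4-(triethoxysilyl)buta-1,3-dien-1-yl]-7-oxabicyclo[4.1.0]hept-3-en-3-yl]-10-methylundeca-2,4,6-trienamide | CC(C)CC/C=C/C=C/C=C/C(=O)NC1=C[C@@](O)(/C=C/C=C/[Si](OCC)(OCC)OCC)[C@H]2O[C@H]2C1=O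
F2 | step 1 | (2R,3R)-2,3-diphenyl-1,4-dioxaspiro[4.5]deca-6,9-dien-8-one | O=C1C=CC2(C=C1)O[C@H](c1ccccc1)[C@@H](c1ccccc1)O2
F3 | step 1 | (1S,6R)-epoxy ketone 2 in which the dimethyl ketal is replaced by the (4R,5R)-4,5-diphenyl-1,3-dioxolane spiroketal | O=C1C=CC2(O[C@H](c3ccccc3)[C@@H](c3ccccc3)O2)[C@@H]4O[C@H]14
F4 | step 1 | (1S,2R,6R)-carbinol 7 in which the dimethyl ketal is replaced by the (4R,5R)-4,5-diphenyl-1,3-dioxolane spiroketal | C[Si](C)(C)C#C/C=C/[C@@]1(O)C=CC2(O[C@H](c3ccccc3)[C@@H](c3ccccc3)O2)[C@@H]4O[C@H]14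
F5 | step 11 | (2E,4E,6E)-10-methylundeca-2,4,6-trienethioic S-acid | CC(C)CC/C=C/C=C/C=C/C(=O)S
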